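**Cedar's leftover.** At 5.00 h cedar held 30.0% of its charge outside both readings, and I could not say what that was. The share of complex with two exchanged in the two read products (the selectivity) needs no account of it, so I followed that share.

| flask | starting complex | incoming ligand | leaving ligand | temperature | remark | time |
|---|---|---|---|---|---|---|
| oak | 0.25 M | 2 equiv | 2 equiv | −35 °C | run made earlier |  |
| cedar | 0.35 M | 2 equiv | 2 equiv | −20 °C | run made earlier |  |
| ash | 0.55 M | 2 equiv | 2 equiv | −35 °C | run made earlier |  |
| green | 0.25 M | 2.00 equiv (fed, over 1.5 h) | 2.00 equiv | −20 °C | all else is in the flask from the start; the feed brings no volume worth counting | 4.0 h |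
| red | 0.25 M (fed, over 1.5 h) | 2.00 equiv | 2.00 equiv |  | the addition at −60 °C, then warmed to −20 °C; the feed brings no volume worth counting | 4.0 h |
| amber | 0.25 M (fed, over 1.5 h) | 2.00 equiv | 2.00 equiv | −20 °C | all else is in the flask from the start; the feed brings no volume worth counting | 4.0 h |
| grey | 0.25 M | 2.00 equiv | 2.00 equiv | −20 °C | everything together at the start | 4.0 h |

- oak (time / h: complex with two exchanged / %, side product / %): 0.667: 3.6, 0.3; 1.00: 6.8, 0.2; 1.33: 8.5, 0.3; 2.00: 13.6, 0.6; 3.00: 20.6, 2.1; 5.00: 33.3, 3.8; 8.00: 41.3, 7.0
- cedar (time / h: complex with two exchanged / %, side product / %): 0.667: 25.5, 4.4; 1.33: 36.2, 11.8; 2.00: 39.8, 17.2; 3.00: 40.2, 24.7; 4.00: 37.7, 31.6; 5.00: 32.4, 37.6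
- ash (time / h: complex with two exchanged / %, side product / %): 0.833: 13.5, 0; 1.33: 22.3, 0.5; 2.00: 29.9, 1.9; 3.00: 41.1, 3.2; 4.00: 48.6, 4.5; 6.00: 55.6, 7.0; 10.0: 60.1, 12.3

(readings scatter by 0.5 percentage points)

- a reading or a percentage of complex with two exchanged counts all its forms, free or not

- the flask with the highest share of complex with two exchanged in complex with two exchanged plus side product ("all alike" if they lie within 1.5 percentage points) (green / red / amber / grey / all alike)
- share of complex with two exchanged in complex with two exchanged plus side product at the end, green
- share of complex with two exchanged in complex with two exchanged plus side product at the end, red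
- share of complex with two exchanged in complex with two exchanged plus side product at the end, amber
- share of complex with two exchanged in complex with two exchanged plus side product at the end, grey

**What matters.** I first asked which figures had to be good. Concentration seemed not to be one: oak and ash differ 2.20-fold in starting complex, yet their shares at 3.00 h read 90.7% and 92.8%, on side-product readings of 2.1% and 3.2% with a scatter of 0.5 percentage points. Temperature was one: oak needed 8.00 h for its complex with two exchanged to read 41.3%, while cedar, which was also more concentrated, read 39.8% at 2.00 h, so I took an hour at −20 °C as worth roughly 4.00 at −35 °C, a rough reading with both differences in it. Cedar, at the temperature of the flasks, therefore became my ruler. Time was another: cedar's share falls from 65.6%, midway between its readings at 2.00 h and 3.00 h, to 54.4% at 4.00 h, a drop of 11 points.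

**The number.** Red's feed at −60 °C, colder than oak, I counted as nothing at first, which leaves red 2.50 h. That is its warm age: the hours the average portion of the charge has spent with its partners at −20 °C. Green and amber, whose steady feeds deliver the average portion at mid-feed, have 3.25 h, and grey has 4.0 h. The ruler gives 65.6% for red, 60.0% for green and amber, and 54.4% for grey. On a second round I put the cold hours back at oak's pace, a generous estimate of 0.375 h. That takes 2.8 points from red, leaving 62.8%, still above 60.0%, so I put red first.

**The result.** The forecast, which differed from me, gave 62%, 63%, 66% and 54% for green, red, amber and grey and chose amber, holding that selectivity “depends mostly on product age”. The flasks give 60.3%, 67.5%, 59.4% and 54.8% in that order, with red highest.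

    starting complex + incoming ligand ⇌ leaving ligand + complex with one exchanged (K = 41.2, k = 6.33 × 10⁻⁴ /M/s, Ea = 51.0 kJ/mol, ΔH = −90.0 kJ/mol)
    complex with one exchanged + incoming ligand ⇌ leaving ligand + complex with two exchanged (K = 2.32, k = 0.00178 /M/s, Ea = 49.0 kJ/mol, ΔH = −11.0 kJ/mol)
    crystals ⇌ complex with two exchanged, rate k3*(cs3 - [complex with two exchanged]) while solid is left; crystals form when [complex with two exchanged] > cs3 (solubility = 19.0 mM, k = 0.00209 /s)
    leaving ligand + complex with two exchanged → side product (k = 3.28 × 10⁻⁴ /M/s, Ea = 62.0 kJ/mol)
    complex with two exchanged + incoming ligand ⇌ idle adduct, settled at all times (K = 2.20 /M, ΔH = −11.0 kJ/mol)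
    (constants at −20 °C)

At the end red held 17.2% side product and grey 27.8%. Per hour of warm age that is 0.0688 /h of the charge in red and 0.0695 /h in grey. Grey read at 2.50 h has red's warm age of 2.50 h, and it holds 17.2% side product at a share of 67.6%.

All runs are simulated on assumed constants; the scatter is artificial.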